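The ten-membered carbocycle is disconnected at C9–C10 (germacrane numbering). The ring segment C8(O)–C9H2–C10(CH3)=C1H is a homoallylic alcohol next to an E-trisubstituted alkene. This is the signature of a reductive union of a terminal epoxide (C8–C9) with a methyl-capped alkyne (C10≡C1). One nickel-catalysed operation should forge C9–C10, fix the E geometry by syn delivery of carbon and hydrogen, close the ring and release C8–OH as the only free hydroxyl, ready for the isovanilloyl ester. The precursor is an acyclic epoxy-enyne that already holds the (E)-C4=C5 alkene and the all-syn C6 silyl ether/C7 isopropyl/C8 triad, made by an Evans aldol and a directed ketone reduction.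

Key step: step 11

Remarks on the chemistry
- **Numbering.** Germacrane numbering is used for ring and chain compounds alike: C1–C10 are the ring carbons, C11–C13 the isopropyl group, C14 the methyl on C10 and C15 the methyl on C4.
- **Configuration.** The target is 4R,5R,6R,7R,8R. In the zigzag C5→C9, O6, the isopropyl group and O8 lie on one side (all-syn). This fits a syn aldol from the (S)-auxiliary followed by a 1,3-syn reduction. Re-derivation of every centre from the target SMILES shows that precursor 20 and product 22 carry the target's spatial arrangement at C6, C7 and C8. The CIP letters change along the route only because substituent priorities change. No centre is inverted.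
- **Epoxide relation.** The C5–O/C6–O relation is erythro (anti in the zigzag). Attack from the ring periphery on the A(1,3)-minimised conformer (H6 eclipsing C4=C5) would give the threo isomer. The erythro isomer needs O6 near the alkene plane and C7 perpendicular to it, which is the geometry of metal-alkoxide-directed oxygen transfer. A titanium–tartrate catalyst of the matching handedness is therefore used.
- **Precursor design.** O6 carries a triethylsilyl group. It tolerates nickel, phosphine and borane, yet it leaves under buffered HF. That avoids basic fluoride (risk of O8→O6 acyl shift across the syn-1,3 pair) and avoids acid strong enough to cyclise the germacradiene.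
- **Temperature.** All operations after ring closure stay at or below 40 °C, to avoid Cope rearrangement.
- **Assumption.** The target SMILES is taken as the authority for the epoxide configuration.

Step 1
Reactants: 1 (S)-4-benzyl-1,3-oxazolidin-2-one; 2 isovaleryl chloride
Product: 3 (S)-4-benzyl-3-(3-methylbutanoyl)-1,3-oxazolidin-2-one
Conditions: Et3N, DMAP (cat.), CH2Cl2, 0 °C → rt
Reagents that add atoms: none
Why: N-acylation of the carbamate nitrogen by the acid chloride under nucleophilic catalysis is a standard imide formation and touches no stereocentre.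

Step 2
Reactants: 3 (S)-4-benzyl-3-(3-methylbutanoyl)-1,3-oxazolidin-2-one; 4 (tert-butyldimethylsilyloxy)acetaldehyde
Product: 6 (4S)-4-benzyl-3-[(2S,3S)-4-(tert-butyldimethylsilyloxy)-3-hydroxy-2-(propan-2-yl)butanoyl]-1,3-oxazolidin-2-one, via boron enolate 5 (not isolated)
Conditions: Bu2BOTf, Et3N, CH2Cl2, −78 → 0 °C; 4, −78 → 0 °C; H2O2, MeOH, pH 7 buffer, 0 °C
Reagents that add atoms: none
Why: Evans syn aldol, in which the (Z)-boron enolate 5 reacts through a chair Zimmerman–Traxler transition state on the face away from the benzyl group and so sets C7 (S) and C8 (S) in the required syn relation.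

Step 3
Reactants: 6 Evans syn aldol adduct
Product: 7 (2S,3S)-4-(tert-butyldimethylsilyloxy)-3-hydroxy-N-methoxy-N-methyl-2-(propan-2-yl)butanamide
Conditions: MeONHMe·HCl, AlMe3, CH2Cl2, −20 °C → rt; aq. potassium sodium tartrate
Reagents that add atoms: N,O-dimethylhydroxylamine hydrochloride, CNOC.Cl
Why: Weinreb aminolysis by the aluminium amide, steered to the exocyclic carbonyl by the C8 aluminium alkoxide, releases the auxiliary without touching C7 or C8.

Step 4
Reactants: 8 hexa-1,5-diyne
Product: 10 hepta-1,5-diyne, via lithium acetylide 9 (not isolated)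
Conditions: 8 (3 equiv), n-BuLi (1 equiv), THF, −78 °C; MeI, −78 °C → rt; distillation
Reagents that add atoms: iodomethane, CI
Why: Alkylation of a terminal acetylide, where the excess of volatile diyne suppresses double methylation and is removed by distillation together with any inert octa-2,6-diyne.

Step 5
Reactants: 10 hepta-1,5-diyne
Product: 12 (E)-1-iodo-2-methylhept-1-en-5-yne, via alkenylalane 11 (not isolated)
Conditions: AlMe3, Cp2ZrCl2 (cat.), CH2Cl2, 0 °C → rt; I2, THF, −30 °C
Reagents that add atoms: trimethylaluminium, C[Al](C)C; iodine, II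
Why: Negishi carboalumination adds methyl and aluminium syn across the terminal alkyne (the internal alkyne reacts far more slowly), and iodinolysis with retention gives the E iodide that carries C15 and the future (E)-C4=C5 alkene.

Step 6
Reactants: 7 Weinreb amide; 12 (E)-1-iodo-2-methylhept-1-en-5-yne
Product: 14 (2S,3S,5E)-1-(tert-butyldimethylsilyloxy)-2-hydroxy-6-methyl-3-(propan-2-yl)undec-5-en-9-yn-4-one, via alkenyllithium 13 (not isolated)
Conditions: 12 (2.3 equiv), t-BuLi (4.6 equiv), Et2O, −78 °C; 7, THF, −78 → −40 °C; AcOH, −78 °C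
Reagents that add atoms: none
Why: Iodine–lithium exchange with retention of geometry followed by Weinreb ketone synthesis, in which one equivalent of 13 deprotonates C8–OH and the chelated tetrahedral adduct prevents over-addition, while the cold acidic quench avoids retro-aldol cleavage.

Step 7
Reactants: 14 β-hydroxy enone
Product: 16 (2S,3R,4S,5E)-1-(tert-butyldimethylsilyloxy)-6-methyl-3-(propan-2-yl)undec-5-en-9-yne-2,4-diol, via boron chelate 15 (not isolated)
Conditions: Et2BOMe, THF/MeOH 4:1, −78 °C; NaBH4, −78 °C; repeated evaporation from MeOH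
Reagents that add atoms: none
Why: Narasaka–Prasad reduction, in which external hydride attacks the C6 carbonyl of the half-chair chelate 15 axially, on the side opposite to the pseudo-axial isopropyl group, and so gives the 1,3-syn diol (C6 set relative to C8) by clean 1,2-reduction of the enone.

Step 8
Reactants: 16 syn-1,3-diol
Product: 17 (2S,3R,4S,5E)-6-methyl-3-(propan-2-yl)undec-5-en-9-yne-1,2,4-triol
Conditions: Bu4NF, THF, 0 °C → rt
Reagents that add atoms: none
Why: Fluoride cleaves the only silyl ether under non-acidic conditions that spare the ionisable tertiary-type allylic alcohol.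

Step 9
Reactants: 17 triol
Product: 19 (3R,4S,5E)-2,6-dimethyl-3-[(2S)-oxiran-2-yl]undec-5-en-9-yn-4-ol, via primary tosylate 18 (not isolated)
Conditions: TsCl (1.05 equiv), Et3N, Bu2SnO (cat.), CH2Cl2, 0 °C; then K2CO3, MeOH, 0 °C → rt
Reagents that add atoms: none
Why: Stannylene-catalysed sulfonylation picks the primary hydroxyl of the terminal 1,2-diol, and carbonate then triggers a 3-exo-tet Williamson closure by O8, so the C8–O bond and its configuration are kept.

Step 10
Reactants: 19 epoxy alcohol
Product: 20 (3S,4S,5E)-2,6-dimethyl-3-[(2S)-oxiran-2-yl]-4-(triethylsilyloxy)undec-5-en-9-yne (6S,7S,8S in germacrane numbering)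
Conditions: Et3SiCl, imidazole, DMF, 0 °C → rt
Reagents that add atoms: chlorotriethylsilane, CC[Si](Cl)(CC)CC
Why: Silylation of the only remaining hydroxyl under mildly basic conditions that leave the terminal epoxide untouched.

Step 11
Reactants: 20 epoxy-enyne silyl ether
Product: 22 (1(10)E,4E,6S,7S,8R)-6-(triethylsilyloxy)germacra-1(10),4-dien-8-ol, via boryl ether 21 (not isolated)
Conditions: Ni(cod)2 (20 mol %), PBu3 (40 mol %), BEt3 (4 equiv), toluene, 25–40 °C, syringe-pump addition of 20 (final 0.003 M); aq. NaHCO3
Reagents that add atoms: none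
Why: Proposed new method: zerovalent nickel bearing PBu3 should open the BEt3-activated epoxide at the unsubstituted C9 to an oxanickelacyclobutane, the tethered alkyne should insert into Ni–C9 to give the six-membered oxanickelacycle Ni–O8–C8–C9–C10=C1, and ethyl transfer from BEt3, β-hydride elimination (ethene) and C1–H reductive elimination should release boryl ether 21 and the catalyst. The closest known reaction type is the nickel/phosphine/BEt3 reductive coupling of alkynes with monosubstituted epoxides, shown between two molecules and for five- and six-membered rings, flanked by nickel-catalysed alkyne–aldehyde reductive macrocyclisations, whereas a medium-ring alkyne–epoxide closure has not been shown. The ten-membered ring closes endocyclic with respect to the alkyne (bond to the distal carbon C10, both alkyne carbons in the ring) and at the terminal epoxide carbon, so O8 stays outside the carbocycle. No stereocentre is created: the C8–O bond is never broken, C6 and C7 are spectators, and the E geometry of C1=C10 follows from syn addition of C9 and H, which puts C9 and C2 on opposite sides. The step needs bond formation at C10 instead of C1 and at C9 instead of C8; the smaller methyl flank of the alkyne combined with a small phosphine, the avoidance of a nine-membered ring with an exocyclic ethylidene, and the steric bias of a monosubstituted epoxide all point this way, but only the last point rests on precedent. Slow addition at high dilution should hold back dimerisation, the gauche turn of the all-syn C6–C8 segment should bring the termini together, and the trisubstituted C4=C5 alkene and the silyl ether are inert to the catalyst.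

Step 12
Reactants: 23 isovanillic acid (3-hydroxy-4-methoxybenzoic acid)
Product: 25 3-(allyloxy)-4-methoxybenzoic acid, via allyl ester 24 (not isolated)
Conditions: allyl bromide (2.5 equiv), K2CO3, DMF, 50 °C; then aq. NaOH, MeOH, rt; HCl
Reagents that add atoms: allyl bromide, C=CCBr
Why: Williamson allylation of phenol and carboxylate followed by saponification of the allyl ester leaves the aryl allyl ether, which masks the phenol during acylation and oxidation.

Step 13
Reactants: 22 macrocyclic C8 alcohol; 25 3-(allyloxy)-4-methoxybenzoic acid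
Product: 26 (1(10)E,4E,6S,7S,8R)-6-(triethylsilyloxy)germacra-1(10),4-dien-8-yl 3-(allyloxy)-4-methoxybenzoate
Conditions: DCC, DMAP, CH2Cl2, 0 °C → rt
Reagents that add atoms: none
Why: Steglich esterification of the only free hydroxyl, which needs no C6/C8 differentiation and keeps C8 because the C8–O bond is not broken.

Step 14
Reactants: 26 silyl ether ester
Product: 27 (1(10)E,4E,6S,7R,8R)-6-hydroxygermacra-1(10),4-dien-8-yl 3-(allyloxy)-4-methoxybenzoate
Conditions: HF·pyridine, pyridine, THF, 0 °C
Reagents that add atoms: none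
Why: Buffered HF cleaves the secondary triethylsilyl ether without generating an alkoxide, which avoids O8→O6 acyl migration, and it is too weakly acidic to start transannular cyclisation of the 1,5-diene.

Step 15
Reactants: 27 allylic alcohol
Product: 28 (1(10)E,4R,5R,6R,7R,8R)-4,5-epoxy-6-hydroxygermacr-1(10)-en-8-yl 3-(allyloxy)-4-methoxybenzoate
Conditions: Ti(OiPr)4 (0.3 equiv), D-(−)-diisopropyl tartrate (0.36 equiv), t-BuOOH (2 equiv), 4 Å molecular sieves, CH2Cl2, −20 °C
Reagents that add atoms: tert-butyl hydroperoxide, CC(C)(C)OO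
Why: Sharpless asymmetric epoxidation in its matched sense, since the titanium alkoxide of O6 can reach the exposed outer face of C4=C5 only when O6 lies near the alkene plane and C7 stands perpendicular on the inner face, which is both the geometry the E-cyclodecene imposes and the fast-reacting erythro arrangement for D-(−)-tartrate with this C6 configuration, so C4 (R) and C5 (R) are set by ligand and ring together while C1=C10 and the allyl ether, which lack an allylic hydroxyl, stay untouched.

Step 16
Reactants: 28 epoxy alcohol allyl ether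
Product: 29 (1(10)E,4R,5R,6R,7R,8R)-4,5-epoxy-6-hydroxygermacr-1(10)-en-8-yl 3-hydroxy-4-methoxybenzoate (target)
Conditions: Pd(PPh3)4 (5 mol %), morpholine, THF, rt
Reagents that add atoms: none
Why: Tsuji–Trost deallylation, in which zerovalent palladium ionises only the aryl allyl ether and morpholine traps the allyl fragment, while the homoallylic ester, the non-allylic epoxide and the ring alkene offer no ionisable allylic leaving group.

Compound list
1 | (S)-4-benzyl-1,3-oxazolidin-2-one | O=C1N[C@@H](Cc2ccccc2)CO1 | starting material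
2 | isovaleryl chloride | CC(C)CC(Cl)=O | starting material
3 | (S)-4-benzyl-3-(3-methylbutanoyl)-1,3-oxazolidin-2-one | CC(C)CC(=O)N1C(=O)OC[C@@H]1Cc1ccccc1 | intermediate
4 | (tert-butyldimethylsilyloxy)acetaldehyde | CC(C)(C)[Si](C)(C)OCC=O | starting material
5 | (Z)-dibutylboron enolate of 3 | CCCCB(CCCC)O/C(=C\C(C)C)N1C(=O)OC[C@@H]1Cc1ccccc1 | intermediate
6 | Evans syn aldol adduct, (4S)-auxiliary, (2S,3S)-acyl chain (C7 S, C8 S) | O=C1OC[C@H](Cc2ccccc2)N1C(=O)[C@@H](C(C)C)[C@H](O)CO[Si](C)(C)C(C)(C)C | intermediate
7 | (2S,3S)-4-(tert-butyldimethylsilyloxy)-3-hydroxy-N-methoxy-N-methyl-2-(propan-2-yl)butanamide | CON(C)C(=O)[C@@H](C(C)C)[C@H](O)CO[Si](C)(C)C(C)(C)C | intermediate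
8 | hexa-1,5-diyne | C#CCCC#C | starting material
9 | lithium hexa-1,5-diyn-1-ide | [Li]C#CCCC#C | intermediate
10 | hepta-1,5-diyne | CC#CCCC#C | intermediate
11 | (E)-dimethyl(2-methylhept-1-en-5-yn-1-yl)alane | CC#CCC/C(C)=C/[Al](C)C | intermediate
12 | (E)-1-iodo-2-methylhept-1-en-5-yne | CC#CCC/C(C)=C/I | intermediate
13 | (E)-(2-methylhept-1-en-5-yn-1-yl)lithium | CC#CCC/C(C)=C/[Li] | intermediate
14 | (2S,3S,5E)-1-(tert-butyldimethylsilyloxy)-2-hydroxy-6-methyl-3-(propan-2-yl)undec-5-en-9-yn-4-one | CC#CCC/C(C)=C/C(=O)[C@@H](C(C)C)[C@H](O)CO[Si](C)(C)C(C)(C)C | intermediate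
15 | O8-diethylboryl chelate of 14 (boron also bound to the C6 carbonyl oxygen) | CC#CCC/C(C)=C/C(=O)[C@@H](C(C)C)[C@H](OB(CC)CC)CO[Si](C)(C)C(C)(C)C | intermediate
16 | (2S,3R,4S,5E)-1-(tert-butyldimethylsilyloxy)-6-methyl-3-(propan-2-yl)undec-5-en-9-yne-2,4-diol | CC#CCC/C(C)=C/[C@H](O)[C@@H](C(C)C)[C@H](O)CO[Si](C)(C)C(C)(C)C | intermediate
17 | (2S,3R,4S,5E)-6-methyl-3-(propan-2-yl)undec-5-en-9-yne-1,2,4-triol | CC#CCC/C(C)=C/[C@H](O)[C@@H](C(C)C)[C@H](O)CO | intermediate
18 | primary (C9) 4-methylbenzenesulfonate of 17 | CC#CCC/C(C)=C/[C@H](O)[C@@H](C(C)C)[C@H](O)COS(=O)(=O)c1ccc(C)cc1 | intermediate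
19 | (3R,4S,5E)-2,6-dimethyl-3-[(2S)-oxiran-2-yl]undec-5-en-9-yn-4-ol | CC#CCC/C(C)=C/[C@H](O)[C@@H](C(C)C)[C@H]1CO1 | intermediate
20 | (3S,4S,5E)-2,6-dimethyl-3-[(2S)-oxiran-2-yl]-4-(triethylsilyloxy)undec-5-en-9-yne (key-step precursor) | CC#CCC/C(C)=C/[C@H](O[Si](CC)(CC)CC)[C@@H](C(C)C)[C@H]1CO1 | intermediate
21 | O8-diethylboryl ether of 22 | CCB(CC)O[C@@H]1C/C(C)=C/CC/C(C)=C/[C@H](O[Si](CC)(CC)CC)[C@H]1C(C)C | intermediate
22 | (1(10)E,4E,6S,7S,8R)-6-(triethylsilyloxy)germacra-1(10),4-dien-8-ol (key-step product) | O[C@@H]1C/C(C)=C/CC/C(C)=C/[C@H](O[Si](CC)(CC)CC)[C@H]1C(C)C | intermediate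
23 | isovanillic acid | COc1ccc(C(=O)O)cc1O | starting material
24 | allyl 3-(allyloxy)-4-methoxybenzoate | C=CCOC(=O)c1ccc(OC)c(OCC=C)c1 | intermediate
25 | 3-(allyloxy)-4-methoxybenzoic acid | C=CCOc1cc(C(=O)O)ccc1OC | intermediate
26 | (1(10)E,4E,6S,7S,8R)-6-(triethylsilyloxy)germacra-1(10),4-dien-8-yl 3-(allyloxy)-4-methoxybenzoate | C=CCOc1cc(ccc1OC)C(=O)O[C@@H]1C/C(C)=C/CC/C(C)=C/[C@H](O[Si](CC)(CC)CC)[C@H]1C(C)C | intermediate
27 | (1(10)E,4E,6S,7R,8R)-6-hydroxygermacra-1(10),4-dien-8-yl 3-(allyloxy)-4-methoxybenzoate | C=CCOc1cc(ccc1OC)C(=O)O[C@@H]1C/C(C)=C/CC/C(C)=C/[C@H](O)[C@H]1C(C)C | intermediate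
28 | (1(10)E,4R,5R,6R,7R,8R)-4,5-epoxy-6-hydroxygermacr-1(10)-en-8-yl 3-(allyloxy)-4-methoxybenzoate | C=CCOc1cc(ccc1OC)C(=O)O[C@@H]1C/C(C)=C/CC[C@@]2(C)O[C@@H]2[C@H](O)[C@H]1C(C)C | intermediate
29 | (1(10)E,4R,5R,6R,7R,8R)-4,5-epoxy-6-hydroxygermacr-1(10)-en-8-yl 3-hydroxy-4-methoxybenzoate | COc1ccc(C(=O)O[C@@H]2C/C(C)=C/CC[C@@]3(C)O[C@@H]3[C@H](O)[C@H]2C(C)C)cc1O | target

Total step count: 16. Longest linear sequence: 13 steps (1–3, 6–11, 13–16).

Steps most likely to fail

**Step 11.**
- What may go wrong: insertion of the alkyne through C1 (nine-membered ring with an exocyclic ethylidene), intermolecular coupling outrunning ring closure, or consumption of the epoxide by simple reduction or by the phosphine.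
- Fallback (known chemistry; sets out from triol 17, comes back at 22): the same C9–C10 bond is closed by a Nozaki–Hiyama–Kishi reaction of a regiodefined alkenyl iodide with a C9 aldehyde, and the surplus C9 oxygen is then removed. Et3SiCl/imidazole converts 17 into the tris(triethylsilyl) ether F1. Hydrozirconation with excess Cp2Zr(H)Cl under equilibrating conditions (zirconium settles on the methyl-bearing C10), followed by iodinolysis, gives the (E)-C10 alkenyl iodide F2. Swern conditions cleave and oxidise only the primary silyl ether to the aldehyde F3. CrCl2 with catalytic NiCl2 in DMSO/THF at high dilution closes the ring to the C9 allylic alcohol F4; both C9 epimers serve. MsCl/Et3N gives the mesylate F5. Bu4NF frees O8, which displaces the mesylate while the C8–O bond is kept, and this gives the alkenyl oxirane F6 with free C6–OH. Et3SiCl/imidazole gives the silyl ether F7. Palladium-catalysed formate hydrogenolysis (Pd2(dba)3·CHCl3, PBu3, HCO2H, Et3N, THF) then delivers hydride to the allylic C9 and returns the homoallylic alcohol 22.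

**Step 15.**
- What may go wrong: poor facial selectivity if oxygen transfer proceeds through the A(1,3)-minimised conformer, sluggish turnover because C15 is cis to the carbinol carbon, or Lewis-acid-triggered transannular opening of the new epoxide.
- Fallback (sets out from epoxy alcohol 19, comes back at 28): the oxidation is moved to the acyclic stage, where no ring conformation can oppose the matched titanium–tartrate transition state. Ti(OiPr)4/D-(−)-diisopropyl tartrate/t-BuOOH on 19 gives the bis-epoxy alcohol F8. Et3SiCl/imidazole gives the silyl ether F9. The ring closure of step 11 is then run on F9, whose trisubstituted epoxide should be far less prone to opening by nickel than the terminal one, to give the epoxy macrocycle F10. Steglich acylation with 25 gives the ester F11, and buffered HF·pyridine then gives 28.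

**Step 3.**
- What may go wrong: attack of the aluminium amide at the ring carbonyl of the auxiliary instead of the hindered α-isopropyl acyl carbonyl, or retro-aldol cleavage of the aluminium aldolate.
- Fallback (sets out from 2 and 4, comes back at 7): a more labile auxiliary replaces steps 1–3. Commercial (S)-4-benzyl-1,3-thiazolidine-2-thione is acylated with 2 (Et3N, DMAP, CH2Cl2) to the N-isovaleryl thiazolidinethione F12. Its chlorotitanium enolate (TiCl4, i-Pr2NEt, N-methylpyrrolidinone, CH2Cl2, −78 → 0 °C) adds to 4 through a non-chelated chair to give the syn aldol adduct F13, which has the same C7/C8 configuration as 6. The thione auxiliary is then displaced directly by MeONHMe·HCl/imidazole at rt, without aluminium, to give 7.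

Further compounds
F1 | step 11 | 6,8,9-tris(triethylsilyl) ether of triol 17 | CC#CCC/C(C)=C/[C@H](O[Si](CC)(CC)CC)[C@@H](C(C)C)[C@H](O[Si](CC)(CC)CC)CO[Si](CC)(CC)CC
F2 | step 11 | (1(10)E)-C10 alkenyl iodide derived from F1 | I/C(C)=C/CC/C(C)=C/[C@H](O[Si](CC)(CC)CC)[C@@H](C(C)C)[C@H](O[Si](CC)(CC)CC)CO[Si](CC)(CC)CC
F3 | step 11 | C9 aldehyde with C10 iodide and 6,8-bis(triethylsilyl) ethers | I/C(C)=C/CC/C(C)=C/[C@H](O[Si](CC)(CC)CC)[C@@H](C(C)C)[C@H](O[Si](CC)(CC)CC)C=O
F4 | step 11 | (1(10)E,4E)-6,8-bis(triethylsilyloxy)germacra-1(10),4-dien-9-ol, C9 epimers | CC[Si](CC)(CC)O[C@@H]1C(O)/C(C)=C/CC/C(C)=C/[C@H](O[Si](CC)(CC)CC)[C@H]1C(C)C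
F5 | step 11 | C9 methanesulfonate of F4 | CC[Si](CC)(CC)O[C@@H]1C(OS(C)(=O)=O)/C(C)=C/CC/C(C)=C/[C@H](O[Si](CC)(CC)CC)[C@H]1C(C)C
F6 | step 11 | (1(10)E,4E)-8,9-epoxygermacra-1(10),4-dien-6-ol | O1[C@@H]2C1/C(C)=C/CC/C(C)=C/[C@H](O)[C@H]2C(C)C
F7 | step 11 | (1(10)E,4E)-8,9-epoxy-6-(triethylsilyloxy)germacra-1(10),4-diene | O1[C@@H]2C1/C(C)=C/CC/C(C)=C/[C@H](O[Si](CC)(CC)CC)[C@H]2C(C)C
F8 | step 15 | acyclic 4,5:8,9-bis-epoxy C6 alcohol (4R,5R epoxide, erythro to C6) | CC#CCC[C@@]1(C)O[C@@H]1[C@H](O)[C@@H](C(C)C)[C@H]2CO2
F9 | step 15 | C6 triethylsilyl ether of F8 | CC#CCC[C@@]1(C)O[C@@H]1[C@H](O[Si](CC)(CC)CC)[C@@H](C(C)C)[C@H]2CO2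
F10 | step 15 | (1(10)E)-4,5-epoxy-6-(triethylsilyloxy)germacr-1(10)-en-8-ol | O[C@@H]1C/C(C)=C/CC[C@@]2(C)O[C@@H]2[C@H](O[Si](CC)(CC)CC)[C@H]1C(C)C
F11 | step 15 | 3-(allyloxy)-4-methoxybenzoate of F10 | C=CCOc1cc(ccc1OC)C(=O)O[C@@H]1C/C(C)=C/CC[C@@]2(C)O[C@@H]2[C@H](O[Si](CC)(CC)CC)[C@H]1C(C)C
F12 | step 3 | (S)-4-benzyl-3-(3-methylbutanoyl)-1,3-thiazolidine-2-thione | CC(C)CC(=O)N1C(=S)SC[C@@H]1Cc1ccccc1
F13 | step 3 | syn aldol adduct of F12 with 4, (2S,3S)-acyl chain | S=C1SC[C@H](Cc2ccccc2)N1C(=O)[C@@H](C(C)C)[C@H](O)CO[Si](C)(C)C(C)(C)C
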